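The molar second, one mole per litre of L standing for one second, is the unit to read this flask in: the logarithm of [Z], Z being the limiting reagent, charged in less than E, falls in proportion to the molar seconds of L it has met.

Z 0.10 M; E 1.20 equiv; time 20 s; volume of the second phase over the first 1.0

    L ⇌ E, rate k1*([L] - [E]/K1) per volume of the first phase (K1 = 0.408, k1 = 0.0203 /s)
    Z + L → Z.L (k2 = 0.194 /M/s)
    L + Z.L → L.Z.L (k3 = 0.147 /M/s)
    Z.L → D (k4 = 0.00868 /s)
    2 L → L2 (k5 = 0.346 /M/s)
    J ⇌ Z.L, rate k6*(cs6 - [Z.L]) while solid is left; crystals form when [Z.L] > cs6 (cs6 = 0.079 M, k6 = 0.182 /s)

- the Z.L and J together standing at 20 s, as a percentage of the Z charged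
- concentration of Z.L in solution at 10 s, in percent of saturation
- the change that raises the amount of Z.L and J together at 20 s, in percent of the Z charged most ("none" if none brings more than 2 percentage points) (dawn / summer / autumn / midnight / none)
- amount of Z.L and J together at 20 s, in percent of the Z charged, after dawn

- for Z.L the J are counted in
- a step written with two of one species runs at k times the square of its concentration and takes two of it each time
- in the second phase: E; everything else is in the first
- charges count per volume of the first phase; a concentration in a rate is the amount of a species over the volume of its own phase; every rate counts per litre of the first phase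
- as a solid, counted per litre of solution: J
- run time (flask): 20 s

- dawn: doubling the dissolution coefficient of step 6, all else as stated
- summer: doubling the transfer coefficient of step 1, all else as stated
- autumn: doubling the solubility in step 6, all else as stated
- midnight: doubling the amount of E, all else as stated

My own reckoning calls the time integral of [L] the exposure X. Step 2 makes ln[Z] fall with the rate constant times [L], so the fraction of Z taken is one minus the exponential of minus 0.194 /M/s times X. X therefore needs the curve of [L].

[L] starts at nothing and rises with the slope set by the feed from E:

F = 0.00597 M/s

With equal phases, the net feed weakens as E empties and L fills. With the capture of L by Z added at the charged level of Z, the reckoning counts [L] as lost with a first-order constant: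

r = 0.0895 /s

The pairing of L takes 0.692 /M/s times [L] squared. Setting F equal to these losses gives the estimated standing level of L, the level the drawn curve runs into:

[L]* = 0.0485 M

Level over slope places the knee:

τ = 8.13 s

Drawing [L] as an exponential rise to [L]* with this τ, the exposure is [L]* times the time less τ times the part of the rise completed:

X at 20 s = 0.610 M·s, so y = 11.2%

X at 10 s = 0.206 M·s, so sat = 4.96%

This y counts Z taken, so it stands somewhat high, as a little Z.L goes on to other products. Z.L reaches about 0.0112 M, less than the solubility, so no crystals form, and dawn leaves 11.2%.

Midnight doubles F to 0.0119 M/s and lifts the level to 0.0818 M. Summer doubles F too, but it also strengthens the back-transfer, raising the loss constant to 0.160 /s, so its level is 0.0595 M, lower than midnight's, though reached sooner. Scored by exposure gained, the choice is midnight.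

The forecast gives y 9.8%, sat 4.9%, yb 9.8% and best midnight, holding that “Doubling E doubles the feed of L throughout the run”. Its y stands below mine.

The simulation gives y 9.94%, sat 4.91%, yb 9.94% and best midnight, with midnight gaining 6.5 percentage points and summer 3.1 points. The saturation of Z.L makes no difference here.

The slow crossing of E holds y down: without that drag this flask reaches 16.3% instead of 9.94%, though that gain is 7.1% of what is missing. For the neighbour flask, read at 30 s, the same level and knee give an exposure of 1.07 M·s, so 18.7% of Z taken. The simulated neighbour flask has 17.7% of Z taken and 14.7% standing as Z.L.

(The numbers are assumed, and the outcome is calculated.)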